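**Plan**
- Cuts, in order: the two O–MOM bonds, then C3–C4 of the pyranone (ring C), then the ether bond O1–C2, then the aryl–prenyl bonds at C6 (ring A) and C3' (ring B).
- Enabling feature: the 4'-OH of ring B is para to C1', so C3 is the exocyclic carbon of a latent p-quinone methide. C4 is an aldehyde-level carbon on C4a of ring A, and the chain C8a–O1–C2 keeps it at six-ring distance from C3.
- Forward: rings A and B are purchased arenes. Ring A gets its prenyl group by a para-Claisen–Cope shift and ring B by direct C-prenylation. The halves are joined at O1–C2 by phenacylation, redox adjustment and acetylation give the racemic 4-hydroxybenzylic acetate, and ring C closes last.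
- Stereochemistry: C3 is the only stereocentre. The racemic benzylic centre vanishes in the planar quinone methide, and a chiral triazolylidene then sets C3. The one step that follows is aprotic and free of base.

Key step: step 12

Assumption: the catalyst enantiomer in step 12 is taken to be the one that favours 3R. The two mirror images are equally available.

**Step 1**
Reactants: 1 2,4,6-trihydroxybenzaldehyde
Product: 2 2-hydroxy-4,6-bis(methoxymethoxy)benzaldehyde
Conditions: MOMCl (2.1 equiv), i-Pr2NEt, CH2Cl2, 0 °C → rt
Reagents that add atoms: chloromethyl methyl ether (MOMCl), COCCl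
Why: Base-mediated O-alkylation (MOM protection): the 4-OH and one of the two equivalent ortho hydroxyls react, while the last hydroxyl is held in a hydrogen bond to the formyl oxygen and stays free when the reagent is limited to two equivalents.

**Step 2**
Reactants: 2 2-hydroxy-4,6-bis(methoxymethoxy)benzaldehyde; 3 prenyl bromide (1-bromo-3-methylbut-2-ene)
Product: 4 2,4-bis(methoxymethoxy)-6-(3-methylbut-2-enyloxy)benzaldehyde
Conditions: K2CO3, DMF, rt
Reagents that add atoms: none
Why: Williamson ether synthesis: carbonate in DMF opens the chelate and the phenoxide oxygen displaces bromide from the unhindered allylic carbon in an SN2 reaction.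

**Step 3**
Reactants: 4 2,4-bis(methoxymethoxy)-6-(3-methylbut-2-enyloxy)benzaldehyde
Product: 7 6-hydroxy-2,4-bis(methoxymethoxy)-3-(3-methylbut-2-enyl)benzaldehyde, via ortho-dienone 5 (not isolated), via para-dienone 6 (not isolated)
Conditions: PhNEt2, 200 °C, sealed tube, Ar
Reagents that add atoms: none
Why: Aromatic para-Claisen (Claisen–Cope) rearrangement, well established on the analogous acetophenone ethers: the first [3,3] shift to the only free ortho carbon gives 5 with an inverted 1,1-dimethylallyl group, steric strain drives a second [3,3] shift to the para carbon between the two MOM ethers (6), and tautomerisation leaves a normal prenyl group para to the freed hydroxyl, which is the C6/O1 relation of the target.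

**Step 4**
Reactants: 8 4-hydroxyacetophenone; 3 prenyl bromide
Product: 9 4-hydroxy-3-(3-methylbut-2-enyl)acetophenone
Conditions: KOH, H2O, rt
Reagents that add atoms: none
Why: Direct ortho C-alkylation of a phenoxide in water, where hydrogen bonding to the phenoxide oxygen diverts the allylic bromide to the ring carbon (para position blocked, both ortho positions equivalent); the neutral O-prenyl ether that forms alongside is separated by extraction of 9 into base.

**Step 5**
Reactants: 9 4-hydroxy-3-(3-methylbut-2-enyl)acetophenone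
Product: 10 3-(3-methylbut-2-enyl)-4-(triisopropylsilyloxy)acetophenone
Conditions: TIPSCl, imidazole, DMF, rt
Reagents that add atoms: chlorotriisopropylsilane (TIPSCl), CC(C)[Si](Cl)(C(C)C)C(C)C
Why: Imidazole-promoted silylation of the phenol; TIPS is taken because this silyl ether later stands para to a ketone during a carbonate-mediated alkylation, where a smaller silyl group would be at risk.

**Step 6**
Reactants: 10 3-(3-methylbut-2-enyl)-4-(triisopropylsilyloxy)acetophenone
Product: 12 2-bromo-1-[3-(3-methylbut-2-enyl)-4-(triisopropylsilyloxy)phenyl]ethanone, via silyl enol ether 11 (not isolated)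
Conditions: LiHMDS, TMSCl, THF, −78 → 0 °C; then NBS (1.0 equiv), −78 °C
Reagents that add atoms: N-bromosuccinimide, O=C1CCC(=O)N1Br; chlorotrimethylsilane, C[Si](C)(C)Cl (its silyl group is found in 11 only)
Why: α-Bromination of a ketone by way of its silyl enol ether: the enol ether 11 is far more nucleophilic than the trisubstituted prenyl double bond, so one equivalent of NBS at low temperature should be consumed at the enol carbon alone.

**Step 7**
Reactants: 7 6-hydroxy-2,4-bis(methoxymethoxy)-3-(3-methylbut-2-enyl)benzaldehyde; 12 2-bromo-1-[3-(3-methylbut-2-enyl)-4-(triisopropylsilyloxy)phenyl]ethanone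
Product: 13 6-{2-oxo-2-[3-(3-methylbut-2-enyl)-4-(triisopropylsilyloxy)phenyl]ethoxy}-2,4-bis(methoxymethoxy)-3-(3-methylbut-2-enyl)benzaldehyde
Conditions: K2CO3, acetone, rt
Reagents that add atoms: none
Why: Williamson alkylation of a phenol with a phenacyl bromide, the standard entry to 2-aryloxy-1-arylethane units and free of the regiochemical ambiguity that an electron-rich styrene oxide would bring; room temperature and the deactivated, doubly flanked aldehyde hold back the Rap–Stoermer aldol closure.

**Step 8**
Reactants: 13 keto aldehyde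
Product: 14 rac-2-[2-(hydroxymethyl)-3,5-bis(methoxymethoxy)-4-(3-methylbut-2-enyl)phenoxy]-1-[3-(3-methylbut-2-enyl)-4-(triisopropylsilyloxy)phenyl]ethanol
Conditions: NaBH4, THF–MeOH, 0 °C
Reagents that add atoms: none
Why: Borohydride reduction of both carbonyl groups, chosen because no hydride tells this ketone from the aldehyde reliably; the new benzylic stereocentre arises racemic, which is harmless since step 12 destroys it.

**Step 9**
Reactants: 14 diol
Product: 15 rac-6-{2-hydroxy-2-[3-(3-methylbut-2-enyl)-4-(triisopropylsilyloxy)phenyl]ethoxy}-2,4-bis(methoxymethoxy)-3-(3-methylbut-2-enyl)benzaldehyde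
Conditions: [Cu(MeCN)4]OTf, 2,2'-bipyridyl, TEMPO (5 mol % each), N-methylimidazole (10 mol %), air, MeCN, rt
Reagents that add atoms: none
Why: Cu(I)/TEMPO-catalysed aerobic alcohol oxidation, which for steric reasons turns over primary (above all electron-rich benzylic) alcohols and leaves secondary alcohols alone, and which does not touch alkenes, acetals or silyl ethers.

**Step 10**
Reactants: 15 hydroxy aldehyde
Product: 16 rac-6-{2-acetoxy-2-[3-(3-methylbut-2-enyl)-4-(triisopropylsilyloxy)phenyl]ethoxy}-2,4-bis(methoxymethoxy)-3-(3-methylbut-2-enyl)benzaldehyde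
Conditions: Ac2O, pyridine, DMAP (cat), CH2Cl2, 0 °C → rt
Reagents that add atoms: acetic anhydride, CC(=O)OC(C)=O
Why: DMAP-catalysed acetylation of the only free hydroxyl group installs the leaving group for the 1,6-elimination.

**Step 11**
Reactants: 16 silyl-protected acetate
Product: 17 rac-6-{2-acetoxy-2-[4-hydroxy-3-(3-methylbut-2-enyl)phenyl]ethoxy}-2,4-bis(methoxymethoxy)-3-(3-methylbut-2-enyl)benzaldehyde
Conditions: TBAF/AcOH (1:1, 1.2 equiv), THF, 0 °C; pH 6–7 buffer work-up
Reagents that add atoms: none
Why: Fluoride cleavage of an aryl silyl ether; acetic acid protonates the phenoxide as soon as it forms, so that loss of the benzylic acetate cannot start, and the alkyl acetate, aldehyde and MOM ethers are inert to buffered fluoride.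

**Step 12**
Reactants: 17 racemic 4-hydroxybenzylic acetate
Product: 19 (3R)-3-[4-hydroxy-3-(3-methylbut-2-enyl)phenyl]-5,7-bis(methoxymethoxy)-6-(3-methylbut-2-enyl)chroman-4-one, via p-quinone methide 18 (not isolated)
Conditions: cis-aminoindanol-derived N-C6F5 triazolium BF4 (20 mol %, the antipode that furnishes (3R)-19), i-Pr2NEt (1.5 equiv), 4 Å MS, PhMe, rt, Ar; 17 added slowly (final 0.01 M)
Reagents that add atoms: none
Why: Proposed new method: the amine takes the 4'-OH proton of 17 and the phenoxide pushes out acetate across ring B, so that both enantiomers converge on the planar p-quinone methide 18, a β-aryloxy type of methide known from lignin model work to persist in solution. The triazolylidene adds to the ring-A aldehyde, a proton shift gives the Breslow enaminol, its nucleophilic carbon (future C4) attacks the methide carbon (future C3) while ring B regains aromaticity, and breakdown of the resulting hydroxy-azolium adduct frees the C4 ketone and returns the carbene. The nearest relatives are the asymmetric intramolecular Stetter cyclisation of salicylaldehyde-derived 4-aryloxycrotonates, which gives 3-substituted chromanones, and the intermolecular carbene-catalysed 1,6-acylation of preformed, tert-butyl-stabilised p-quinone methides by aldehydes. The pyranone closes in the 6-exo-trig mode, because the C3=C1' double bond lies outside the new ring C4–C4a–C8a–O1–C2–C3. C3 is the only new stereocentre and is controlled by the aminoindanol backbone of the catalyst, which shields one face of the enaminol and so admits only one prochiral face of the tethered methide carbon, the former benzylic configuration and the E/Z geometry at the remote prenyl side having no influence on which face that is. Capture has to outrun tautomerisation of 18 to the styryl ether, intermolecular addition of phenol or acetate and enolisation of 19, and this is served by the short O1–C2 tether, by the inductive brake of the β-aryloxy group on acetate loss (low standing concentration of 18), by slow addition at high dilution, by the amine/acetic acid buffer and by the electron-rich ring A, which lowers the acidity of H-3.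

**Step 13**
Reactants: 19 (3R)-5,7-di-O-MOM isoflavanone
Product: 20 (3R)-5,7-dihydroxy-3-[4-hydroxy-3-(3-methylbut-2-enyl)phenyl]-6-(3-methylbut-2-enyl)chroman-4-one
Conditions: ZnBr2, n-PrSH, CH2Cl2, 0 °C, minutes; pH 6 buffer quench
Reagents that add atoms: none
Why: Lewis acid-assisted cleavage of the two formaldehyde acetals by a soft thiol nucleophile (MOM removal), a reaction that is complete within minutes in an aprotic medium without Brønsted acid or base, so that neither enolisation at C3 nor protonation of the prenyl double bonds (chroman formation) gets time to set in and C3 stays R.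

**Compound list**
1 | 2,4,6-trihydroxybenzaldehyde | O=Cc1c(O)cc(O)cc1O | starting material
2 | 2-hydroxy-4,6-bis(methoxymethoxy)benzaldehyde | O=Cc1c(O)cc(OCOC)cc1OCOC | intermediate
3 | prenyl bromide (1-bromo-3-methylbut-2-ene) | CC(C)=CCBr | starting material
4 | 2,4-bis(methoxymethoxy)-6-(3-methylbut-2-enyloxy)benzaldehyde | O=Cc1c(OCC=C(C)C)cc(OCOC)cc1OCOC | intermediate
5 | ortho-dienone: racemic 5-(2-methylbut-3-en-2-yl)-2,4-bis(methoxymethoxy)-6-oxocyclohexa-1,3-diene-1-carbaldehyde | O=CC1=C(OCOC)C=C(OCOC)C(C(C)(C)C=C)C1=O | intermediate (not isolated)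
6 | para-dienone: racemic 3-(3-methylbut-2-enyl)-2,4-bis(methoxymethoxy)-6-oxocyclohexa-1,4-diene-1-carbaldehyde | O=CC1=C(OCOC)C(CC=C(C)C)C(OCOC)=CC1=O | intermediate (not isolated)
7 | 6-hydroxy-2,4-bis(methoxymethoxy)-3-(3-methylbut-2-enyl)benzaldehyde | O=Cc1c(O)cc(OCOC)c(CC=C(C)C)c1OCOC | intermediate
8 | 4-hydroxyacetophenone | CC(=O)c1ccc(O)cc1 | starting material
9 | 4-hydroxy-3-(3-methylbut-2-enyl)acetophenone | CC(=O)c1ccc(O)c(CC=C(C)C)c1 | intermediate
10 | 3-(3-methylbut-2-enyl)-4-(triisopropylsilyloxy)acetophenone | CC(=O)c1ccc(O[Si](C(C)C)(C(C)C)C(C)C)c(CC=C(C)C)c1 | intermediate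
11 | trimethylsilyl enol ether of 10 | C=C(O[Si](C)(C)C)c1ccc(O[Si](C(C)C)(C(C)C)C(C)C)c(CC=C(C)C)c1 | intermediate (not isolated)
12 | 2-bromo-1-[3-(3-methylbut-2-enyl)-4-(triisopropylsilyloxy)phenyl]ethanone | O=C(CBr)c1ccc(O[Si](C(C)C)(C(C)C)C(C)C)c(CC=C(C)C)c1 | intermediate
13 | keto aldehyde: 6-{2-oxo-2-[3-(3-methylbut-2-enyl)-4-(triisopropylsilyloxy)phenyl]ethoxy}-2,4-bis(methoxymethoxy)-3-(3-methylbut-2-enyl)benzaldehyde | O=Cc1c(OCC(=O)c2ccc(O[Si](C(C)C)(C(C)C)C(C)C)c(CC=C(C)C)c2)cc(OCOC)c(CC=C(C)C)c1OCOC | intermediate
14 | racemic diol: 2-[2-(hydroxymethyl)-3,5-bis(methoxymethoxy)-4-(3-methylbut-2-enyl)phenoxy]-1-[3-(3-methylbut-2-enyl)-4-(triisopropylsilyloxy)phenyl]ethanol | OCc1c(OCC(O)c2ccc(O[Si](C(C)C)(C(C)C)C(C)C)c(CC=C(C)C)c2)cc(OCOC)c(CC=C(C)C)c1OCOC | intermediate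
15 | racemic hydroxy aldehyde: 6-{2-hydroxy-2-[3-(3-methylbut-2-enyl)-4-(triisopropylsilyloxy)phenyl]ethoxy}-2,4-bis(methoxymethoxy)-3-(3-methylbut-2-enyl)benzaldehyde | O=Cc1c(OCC(O)c2ccc(O[Si](C(C)C)(C(C)C)C(C)C)c(CC=C(C)C)c2)cc(OCOC)c(CC=C(C)C)c1OCOC | intermediate
16 | racemic acetate: 6-{2-acetoxy-2-[3-(3-methylbut-2-enyl)-4-(triisopropylsilyloxy)phenyl]ethoxy}-2,4-bis(methoxymethoxy)-3-(3-methylbut-2-enyl)benzaldehyde | O=Cc1c(OCC(OC(C)=O)c2ccc(O[Si](C(C)C)(C(C)C)C(C)C)c(CC=C(C)C)c2)cc(OCOC)c(CC=C(C)C)c1OCOC | intermediate
17 | racemic 6-{2-acetoxy-2-[4-hydroxy-3-(3-methylbut-2-enyl)phenyl]ethoxy}-2,4-bis(methoxymethoxy)-3-(3-methylbut-2-enyl)benzaldehyde | O=Cc1c(OCC(OC(C)=O)c2ccc(O)c(CC=C(C)C)c2)cc(OCOC)c(CC=C(C)C)c1OCOC | intermediate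
18 | p-quinone methide: 6-{2-[3-(3-methylbut-2-enyl)-4-oxocyclohexa-2,5-dienylidene]ethoxy}-2,4-bis(methoxymethoxy)-3-(3-methylbut-2-enyl)benzaldehyde (E/Z not defined) | O=C1C=CC(=CCOc2cc(OCOC)c(CC=C(C)C)c(OCOC)c2C=O)C=C1CC=C(C)C | intermediate (not isolated)
19 | (3R)-3-[4-hydroxy-3-(3-methylbut-2-enyl)phenyl]-5,7-bis(methoxymethoxy)-6-(3-methylbut-2-enyl)chroman-4-one | CC(C)=CCc1cc([C@@H]2COc3cc(OCOC)c(CC=C(C)C)c(OCOC)c3C2=O)ccc1O | intermediate
20 | (3R)-5,7,4'-trihydroxy-6,3'-diprenylisoflavanone (CNP0206440.1) | CC(C)=CCc1cc([C@@H]2COc3cc(O)c(CC=C(C)C)c(O)c3C2=O)ccc1O | target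

**Step count**
Total steps: 13. Longest linear sequence: 10 (steps 1–3 or steps 4–6, then steps 7–13).

**Steps most likely to fail**

Step 12. The carbene may add too slowly to an aldehyde that is electron-rich and flanked on both sides. The quinone methide would then drain away through tautomerisation and oligomerisation. Facial selectivity may also be poor.

The fallback uses known chemistry, sets out from keto aldehyde 13 and returns at 19. An achiral triazolium salt with an amine base effects the carbene-catalysed intramolecular crossed aldehyde–ketone benzoin reaction. This forms the same C3–C4 bond and should give the racemic 3-hydroxyisoflavanone F1. SOCl2 in pyridine at 0 °C dehydrates it across C2–C3 to the isoflavone F2.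

Asymmetric transfer hydrogenation with RuCl[(R,R)-TsDPEN](p-cymene) in HCO2H/Et3N first saturates C2=C3. It then reduces the ketone with dynamic kinetic resolution of the labile C3 centre, which should give the cis-(3R,4R)-isoflavan-4-ol F3. Dess–Martin periodinane in CH2Cl2 at 0 °C returns the ketone without touching C3 and gives the (3R)-4'-O-TIPS isoflavanone F4. TBAF/AcOH, as in step 11, then frees the 4'-OH to give 19.

Step 13. The configuration at C3 may erode through Lewis acid-induced enolisation, or a freed phenol may close onto a neighbouring prenyl group.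

The fallback sets out from 19 and returns at 20. It changes the class of protecting group before anything is unmasked. TESOTf with 2,2'-bipyridyl in CH2Cl2 at 0 °C exchanges the two aryl MOM ethers for silyl ethers and silylates the 4'-OH. This gives the isolable (3R)-tris(triethylsilyl) ether F5. Buffered fluoride (TBAF/AcOH, THF, 0 °C) then removes all three silyl groups under the near-neutral conditions of step 11.

Step 7. The base may induce aldol closure of the new ether onto its own aldehyde (the Rap–Stoermer pathway). Silyl transfer from the para-acyl aryl silyl ether to the phenoxide is a second risk.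

The fallback sets out from 12 and returns at 13 without any base in the coupling. Sodium formate in aqueous ethanol displaces bromide to give the phenacyl formate F6. This solvolyses in the same pot to the α-hydroxy ketone F7. A Mitsunobu etherification (PPh3, DIAD, THF, 0 °C) with the acidic phenol 7 then forms the O1–C2 bond under neutral conditions.

**Further compounds**
F1 | step 12 | racemic 3-hydroxy-5,7-bis(methoxymethoxy)-6-(3-methylbut-2-enyl)-3-[3-(3-methylbut-2-enyl)-4-(triisopropylsilyloxy)phenyl]chroman-4-one | CC(C)=CCc1cc(C2(O)COc3cc(OCOC)c(CC=C(C)C)c(OCOC)c3C2=O)ccc1O[Si](C(C)C)(C(C)C)C(C)C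
F2 | step 12 | 5,7-bis(methoxymethoxy)-6-(3-methylbut-2-enyl)-3-[3-(3-methylbut-2-enyl)-4-(triisopropylsilyloxy)phenyl]chromen-4-one | CC(C)=CCc1cc(C2=COc3cc(OCOC)c(CC=C(C)C)c(OCOC)c3C2=O)ccc1O[Si](C(C)C)(C(C)C)C(C)C
F3 | step 12 | cis-(3R,4R)-5,7-bis(methoxymethoxy)-6-(3-methylbut-2-enyl)-3-[3-(3-methylbut-2-enyl)-4-(triisopropylsilyloxy)phenyl]chroman-4-ol | CC(C)=CCc1cc([C@@H]2COc3cc(OCOC)c(CC=C(C)C)c(OCOC)c3[C@@H]2O)ccc1O[Si](C(C)C)(C(C)C)C(C)C
F4 | step 12 | (3R)-5,7-bis(methoxymethoxy)-6-(3-methylbut-2-enyl)-3-[3-(3-methylbut-2-enyl)-4-(triisopropylsilyloxy)phenyl]chroman-4-one | CC(C)=CCc1cc([C@@H]2COc3cc(OCOC)c(CC=C(C)C)c(OCOC)c3C2=O)ccc1O[Si](C(C)C)(C(C)C)C(C)C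
F5 | step 13 | (3R)-6-(3-methylbut-2-enyl)-3-[3-(3-methylbut-2-enyl)-4-(triethylsilyloxy)phenyl]-5,7-bis(triethylsilyloxy)chroman-4-one | CC(C)=CCc1cc([C@@H]2COc3cc(O[Si](CC)(CC)CC)c(CC=C(C)C)c(O[Si](CC)(CC)CC)c3C2=O)ccc1O[Si](CC)(CC)CC
F6 | step 7 | 2-oxo-2-[3-(3-methylbut-2-enyl)-4-(triisopropylsilyloxy)phenyl]ethyl formate | O=COCC(=O)c1ccc(O[Si](C(C)C)(C(C)C)C(C)C)c(CC=C(C)C)c1
F7 | step 7 | 2-hydroxy-1-[3-(3-methylbut-2-enyl)-4-(triisopropylsilyloxy)phenyl]ethanone | O=C(CO)c1ccc(O[Si](C(C)C)(C(C)C)C(C)C)c(CC=C(C)C)c1
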